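(The numbers were drawn at random within sensible limits.)

The time read here, 15 s, is also the dosing time, so the starting complex meets the incoming ligand as it trickles in.

starting complex 2.0 mM; incoming ligand 3.00 mM (fed, over 15 s); time 15 s

    starting complex + incoming ligand ⇌ leaving ligand + complex with one exchanged (K1 = 0.44, k1 = 25 M⁻¹ s⁻¹)
    complex with one exchanged + incoming ligand ⇌ leaving ligand + complex with two exchanged (K2 = 10, k2 = 140 M⁻¹ s⁻¹)
    complex with two exchanged + incoming ligand ⇌ leaving ligand + complex with three exchanged (K3 = 0.98, k3 = 50 M⁻¹ s⁻¹)
    incoming ligand → decomposed reagent (k4 = 0.11 s⁻¹)
    incoming ligand ⇌ dormant form (K5 = 0.14, k5 = 4.0 s⁻¹)

- the reaction counts as stopped when no species that holds the starting complex changes by six tenths of a point or more over the second half of the time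
- run time (flask): 15 s

- at 15 s, what has stopped the reaction, if anything has (forward and back rates have come level / it is still moving / the incoming ligand has run out first / all of the starting complex has reacted)
- part of the starting complex gone at 15 s
- the complex with one exchanged standing at 15 s, as a percentage of the starting complex charged

My reckoning by hand follows the incoming ligand. It relaxes with the dormant form at a half-life of 0.0213 s, far shorter than the 6.3 s in which step 4 by itself halves it, so take step 5 as settled: the pool of both forms is the incoming ligand times 1 + K5.

The pool fills at 0.200 mM s⁻¹. It drains through decomposition and through the starting complex, counted at full charge, at k4 + k1·cM, which on the pool is 0.140 s⁻¹. The incoming ligand therefore climbs towards 1.25 mM and stands at 1.10 mM by the end.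

The starting complex then reacts pseudo-first-order, and the quantity I carry is its exposure, k1 times the time integral of the incoming ligand: 0.273. With the way back left out, 1 − exp(−exposure) gives 23.9% gone. Since 1.10 mM of ligand remains, I expect the flask to be still moving. I reckon nothing for the complex with one exchanged.

The forecast says it is still moving, 21% gone and 10% for the complex with one exchanged, on the grounds that “decomposition, slightly damped by the quick dormant-form equilibrium, competes with the feed”. Its conversion is lower than mine.

The simulation of this flask answers that it is still moving, with 21.4% of the starting complex gone, 10.8% standing as complex with one exchanged and 1.02 mM of incoming ligand left. Backward turnover in step 1 of this flask is 8.1% of the forward one.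

Now take a neighbouring flask, like this one but charged with 5.1 mM of incoming ligand, 2.55 equiv. Both drains in my reckoning are first order in the ligand, so its exposure grows with the charge to 0.464. That gives 37.2% gone and 1.87 mM of incoming ligand standing. The neighbouring flask actually holds 1.73 mM, which is 34% of its charge, the same share as in the first flask, and it has lost 32.3% of its starting complex.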